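**Plan**
- Enabling feature: in each pyranone (ring C and ring F) the stereocentre C2 (C2'') is a benzylic ether carbon. It is bonded to the ring oxygen O1 (O1'') and to an electron-rich aryl ring (B or E). Its neighbour C3 (C3'') is a plain methylene next to the C4 ketone, so C3 can arrive as a ketocarbene that inserts into an O–CH2–aryl C–H.
- Retrosynthesis: remove three phenol silyl ethers, then cut C2–C3 and C2''–C3'' together to reach a bis(diazomethyl ketone). Take both diazo groups back to acetyl groups, then cut O1–CH2 (ring A/ring B), the C2'–C8'' biaryl bond, and O1''–CH2 (ring D/ring E).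
- Building blocks: one mono-silylated 2,6-dihydroxy-4-methoxyacetophenone serves as ring A and, after iodination, as ring D. Ring E comes from syringaldehyde. Ring B comes from isovanillin, as a benzoxaborole.
- Forward order: D–E ether, B–D biaryl, A–B ether, double diazo transfer, rings C and F closed in one operation, desilylation.
- Stereochemistry: both S centres arise in the key step, where the catalyst selects the pro-S hydrogen of each OCH2 group. The flavanones meet no unbuffered base afterwards.

Key step: step 13

Assumption 1: the C2'–C8'' axis carries four ortho substituents and is probably configurationally stable, but the given structure assigns it no descriptor. Compounds 15–19 are therefore carried with a racemic axis, and the two 2S,2''S atropisomers, if they do not interconvert, are separated by chromatography at 21 or 22.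
Assumption 2: one enantiomer of Rh2(PTTL)4 is taken to deliver the carbene to the pro-S hydrogen, and it is the one used.

TIPS = triisopropylsilyl.

**Step 1**
Reactants: 1 2,6-dihydroxy-4-methoxyacetophenone
Product: 2 1-[2-hydroxy-4-methoxy-6-(triisopropylsilyloxy)phenyl]ethanone
Conditions: TIPSCl (1.05 equiv), imidazole, DMF, 0 °C to rt
Reagents that add atoms: triisopropylsilyl chloride, CC(C)[Si](Cl)(C(C)C)C(C)C
Why: Phenol silylation; once one of the two equivalent hydroxyls has reacted, the other is locked in a hydrogen bond to the acetyl group and crowded, so one equivalent of the bulky chloride should stop at the monoether.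

**Step 2**
Reactants: 2 1-[2-hydroxy-4-methoxy-6-(triisopropylsilyloxy)phenyl]ethanone
Product: 3 1-[2-hydroxy-3-iodo-4-methoxy-6-(triisopropylsilyloxy)phenyl]ethanone
Conditions: NIS (1.0 equiv), CH2Cl2, 0 °C, dark
Reagents that add atoms: N-iodosuccinimide, O=C1CCC(=O)N1I
Why: Electrophilic aromatic iodination; C3 (ortho to the free OH, para to OTIPS) is as activated as C5 but much less shielded than C5 beside the silyloxy group, in line with the ortho-to-OH halogenation known for 2-hydroxy-4,6-dialkoxyacetophenones.

**Step 3**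
Reactants: 4 syringaldehyde
Product: 5 3,5-dimethoxy-4-(triisopropylsilyloxy)benzaldehyde
Conditions: TIPSCl, imidazole, DMAP (cat.), DMF, rt to 40 °C
Reagents that add atoms: triisopropylsilyl chloride, CC(C)[Si](Cl)(C(C)C)C(C)C
Why: Phenol silylation; the acidic para-formyl phenol is silylated despite its two flanking methoxy groups, which afterwards shield the Si–O bond.

**Step 4**
Reactants: 5 3,5-dimethoxy-4-(triisopropylsilyloxy)benzaldehyde
Product: 6 [3,5-dimethoxy-4-(triisopropylsilyloxy)phenyl]methanol
Conditions: NaBH4, MeOH/THF, 0 °C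
Reagents that add atoms: none
Why: Borohydride reduction of an aromatic aldehyde, to which the aryl silyl ether is inert.

**Step 5**
Reactants: 3 1-[2-hydroxy-3-iodo-4-methoxy-6-(triisopropylsilyloxy)phenyl]ethanone; 6 [3,5-dimethoxy-4-(triisopropylsilyloxy)phenyl]methanol
Product: 7 1-[2-{[3,5-dimethoxy-4-(triisopropylsilyloxy)benzyl]oxy}-3-iodo-4-methoxy-6-(triisopropylsilyloxy)phenyl]ethanone (ring D–ring E iodide)
Conditions: PPh3, DIAD, THF, 0 °C to rt
Reagents that add atoms: none
Why: Mitsunobu etherification; the acidic ortho-acyl, ortho-iodo phenol and a primary benzylic alcohol couple under neutral conditions that spare both silyl ethers and avoid a labile electron-rich benzyl halide.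

**Step 6**
Reactants: 8 isovanillin
Product: 9 2-bromo-3-hydroxy-4-methoxybenzaldehyde
Conditions: Br2, NaOAc, Fe powder (cat.), AcOH, rt
Reagents that add atoms: bromine, BrBr
Why: Electrophilic aromatic bromination; under these buffered conditions the hydroxyl directs to the ortho position between OH and CHO, the established route to the 2-bromo isomer.

**Step 7**
Reactants: 9 2-bromo-3-hydroxy-4-methoxybenzaldehyde
Product: 10 2-bromo-3,4-dimethoxybenzaldehyde
Conditions: MeI, K2CO3, DMF, rt
Reagents that add atoms: iodomethane, CI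
Why: Williamson O-methylation of the only phenol.

**Step 8**
Reactants: 10 2-bromo-3,4-dimethoxybenzaldehyde
Product: 11 (2-bromo-3,4-dimethoxyphenyl)methanol
Conditions: NaBH4, MeOH, 0 °C
Reagents that add atoms: none
Why: Borohydride reduction of the aldehyde, which leaves the aryl bromide untouched.

**Step 9**
Reactants: 11 (2-bromo-3,4-dimethoxyphenyl)methanol
Product: 14 6,7-dimethoxy-1,3-dihydro-2,1-benzoxaborol-1-ol, via dilithio species 12 (not isolated), via lithium triisopropoxyborate 13 (not isolated)
Conditions: n-BuLi (2.2 equiv), THF, −78 °C; B(OiPr)3, −78 °C to rt; 2 M HCl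
Reagents that add atoms: triisopropyl borate, CC(C)OB(OC(C)C)OC(C)C; water, O
Why: Lithium–bromine exchange on the preformed lithium alkoxide, borate trapping and acid-induced closure onto the neighbouring CH2OH, the standard benzoxaborole synthesis from 2-bromobenzyl alcohols.

**Step 10**
Reactants: 7 ring D–ring E iodide; 14 6,7-dimethoxy-1,3-dihydro-2,1-benzoxaborol-1-ol
Product: 15 1-[2-{[3,5-dimethoxy-4-(triisopropylsilyloxy)benzyl]oxy}-3-[6-(hydroxymethyl)-2,3-dimethoxyphenyl]-4-methoxy-6-(triisopropylsilyloxy)phenyl]ethanone (biaryl alcohol, racemic axis)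
Conditions: Pd2(dba)3 (2.5 mol %), SPhos (10 mol %), K3PO4, toluene/H2O 10:1, 90 °C
Reagents that add atoms: none
Why: Suzuki–Miyaura coupling; the iodide adds readily to zerovalent palladium, the bulky electron-rich biarylphosphine SPhos is the established ligand type for biaryls with four ortho substituents, and the benzoxaborole resists protodeboronation and releases the hydroxymethyl group directly on transmetalation.

**Step 11**
Reactants: 15 biaryl alcohol; 2 1-[2-hydroxy-4-methoxy-6-(triisopropylsilyloxy)phenyl]ethanone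
Product: 16 bis(methyl ketone), 1-[2-({2-[3-acetyl-2-{[3,5-dimethoxy-4-(triisopropylsilyloxy)benzyl]oxy}-6-methoxy-4-(triisopropylsilyloxy)phenyl]-3,4-dimethoxybenzyl}oxy)-4-methoxy-6-(triisopropylsilyloxy)phenyl]ethanone
Conditions: PPh3, DIAD, THF, 0 °C to rt
Reagents that add atoms: none
Why: Mitsunobu etherification; the only free hydroxyl of 15 is a primary, para-methoxy-activated benzylic alcohol and the only acidic partner is the chelated phenol of 2, so the A–B ether should form under neutral conditions that spare the silyl ethers and both ketones.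

**Step 12**
Reactants: 16 bis(methyl ketone)
Product: 19 bis(diazomethyl ketone) (16 with each COCH3 turned into COCH=N2), via bis(lithium enolate) 17 (not isolated), via bis(trifluoroacetyl) diketone 18 (not isolated)
Conditions: LiHMDS (2.4 equiv), THF, −78 °C; CF3CO2CH2CF3, −78 °C; 5% aq HCl quench; crude 18, p-ABSA, Et3N, H2O, MeCN, rt
Reagents that add atoms: 4-acetamidobenzenesulfonyl azide (p-ABSA), CC(=O)Nc1ccc(cc1)S(=O)(=O)N=[N+]=[N-]; 2,2,2-trifluoroethyl trifluoroacetate, O=C(OCC(F)(F)F)C(F)(F)F (its CF3CO groups stay only in 18)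
Why: Detrifluoroacetylative diazo transfer (a Regitz-type transfer to an activated methyl ketone); each kinetic enolate is C-acylated, the 1,3-diketone takes the diazo group from the sulfonyl azide under mild amine base and sheds CF3CO as the N-sulfonyl amide, which is the standard route from methyl ketones to terminal diazomethyl ketones.

**Step 13**
Reactants: 19 bis(diazomethyl ketone)
Product: 21 (2S,2''S)-tris(triisopropylsilyl) ether of the target, via ring F flavanone diazoketone 20 (not isolated)
Conditions: Rh2(PTTL)4, i.e. dirhodium tetrakis[N-phthaloyl-tert-leucinate] (2 mol %, catalyst enantiomer chosen for the required 2S,2''S product), 4 Å MS, CH2Cl2 (high dilution), slow addition of 19, 0 °C to rt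
Reagents that add atoms: none
Why: Each diazo carbon binds to an axial site of the divalent rhodium dimer and loses N2, and the electrophilic carbene carbon C3 (C3'') then takes the neighbouring O–CH2–aryl C–H through a concerted, asynchronous three-centre transition state with hydride-transfer character, which releases the catalyst. The closest known reaction type is the enantioselective intramolecular C–H insertion of 2-alkoxyaryl alpha-diazoketones to chroman-4-ones under chiral dirhodium tetracarboxylates. Ring F and ring C each close by a 1,6-insertion (six-membered, forming C2''–C3'' and C2–C3), the usual 1,5 path being unavailable because position 5 of each chain is the ether oxygen. Insertion goes with retention, so replacing the pro-S hydrogen gives 2S and 2''S, and at both centres the choice between the diastereotopic hydrogens is made by the chiral pocket of the four N-phthaloyl-tert-leucinate ligands. The selectivity needed is insertion over attack of the ether oxygen on the carbene (five-membered oxonium ylide, then 1,2-benzyl shift to a 2-benzylbenzofuran-3-one); it is served by the low basicity of O1 and O1'' (vinylogous ester oxygens), by the para donors of ring B (4'-OMe) and ring E (4'''-OTIPS) that make the C–H hydridic, and by the two ortho substituents that twist each acyl group out of the arene plane and place the carbene over the CH2 group. The silyl ethers prevent O–H insertion, offer no C–H alpha to oxygen and shield O5 and O5'', and slow addition at high dilution holds back carbene dimerisation.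

**Step 14**
Reactants: 21 (2S,2''S)-tris(triisopropylsilyl) ether of the target
Product: 22 (2S,2''S)-5,5'',4'''-trihydroxy-7,3',4',7'',3''',5'''-hexamethoxy-2',8''-biflavanone (target)
Conditions: TBAF (3.3 equiv), AcOH (3.6 equiv), THF, 0 °C
Reagents that add atoms: none
Why: Fluoride desilylation of aryl silyl ethers; acetic acid protonates the phenoxides as they form, so neither retro-oxa-Michael opening of rings C and F nor quinone methide formation from the 4'''-phenoxide should scramble C2 and C2''.

**Compound list**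
1 | 2,6-dihydroxy-4-methoxyacetophenone | CC(=O)c1c(O)cc(OC)cc1O | starting material
2 | 1-[2-hydroxy-4-methoxy-6-(triisopropylsilyloxy)phenyl]ethanone | CC(=O)c1c(O)cc(OC)cc1O[Si](C(C)C)(C(C)C)C(C)C | intermediate
3 | 1-[2-hydroxy-3-iodo-4-methoxy-6-(triisopropylsilyloxy)phenyl]ethanone | CC(=O)c1c(O)c(I)c(OC)cc1O[Si](C(C)C)(C(C)C)C(C)C | intermediate
4 | syringaldehyde | COc1cc(C=O)cc(OC)c1O | starting material
5 | 3,5-dimethoxy-4-(triisopropylsilyloxy)benzaldehyde | COc1cc(C=O)cc(OC)c1O[Si](C(C)C)(C(C)C)C(C)C | intermediate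
6 | [3,5-dimethoxy-4-(triisopropylsilyloxy)phenyl]methanol | COc1cc(CO)cc(OC)c1O[Si](C(C)C)(C(C)C)C(C)C | intermediate
7 | ring D–ring E iodide, 1-[2-{[3,5-dimethoxy-4-(triisopropylsilyloxy)benzyl]oxy}-3-iodo-4-methoxy-6-(triisopropylsilyloxy)phenyl]ethanone | CC(=O)c1c(OCc2cc(OC)c(O[Si](C(C)C)(C(C)C)C(C)C)c(OC)c2)c(I)c(OC)cc1O[Si](C(C)C)(C(C)C)C(C)C | intermediate
8 | isovanillin | COc1ccc(C=O)cc1O | starting material
9 | 2-bromo-3-hydroxy-4-methoxybenzaldehyde | COc1ccc(C=O)c(Br)c1O | intermediate
10 | 2-bromo-3,4-dimethoxybenzaldehyde | COc1ccc(C=O)c(Br)c1OC | intermediate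
11 | (2-bromo-3,4-dimethoxyphenyl)methanol | COc1ccc(CO)c(Br)c1OC | intermediate
12 | lithium (2-lithio-3,4-dimethoxyphenyl)methanolate (not isolated) | [Li]OCc1ccc(OC)c(OC)c1[Li] | intermediate
13 | dilithium salt of the aryl(triisopropoxy)borate alkoxide (not isolated) | [Li+].[Li+].[O-]Cc1ccc(OC)c(OC)c1[B-](OC(C)C)(OC(C)C)OC(C)C | intermediate
14 | 6,7-dimethoxy-1,3-dihydro-2,1-benzoxaborol-1-ol | COc1ccc2c(c1OC)B(O)OC2 | intermediate
15 | biaryl alcohol (racemic axis) | CC(=O)c1c(OCc2cc(OC)c(O[Si](C(C)C)(C(C)C)C(C)C)c(OC)c2)c(-c2c(CO)ccc(OC)c2OC)c(OC)cc1O[Si](C(C)C)(C(C)C)C(C)C | intermediate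
16 | bis(methyl ketone) (racemic axis) | COc1cc(O[Si](C(C)C)(C(C)C)C(C)C)c(C(C)=O)c(c1)OCc1ccc(OC)c(OC)c1-c1c(OC)cc(O[Si](C(C)C)(C(C)C)C(C)C)c(C(C)=O)c1OCc1cc(OC)c(O[Si](C(C)C)(C(C)C)C(C)C)c(OC)c1 | intermediate
17 | bis(lithium enolate) of 16 (not isolated) | COc1cc(O[Si](C(C)C)(C(C)C)C(C)C)c(C(=C)O[Li])c(c1)OCc1ccc(OC)c(OC)c1-c1c(OC)cc(O[Si](C(C)C)(C(C)C)C(C)C)c(C(=C)O[Li])c1OCc1cc(OC)c(O[Si](C(C)C)(C(C)C)C(C)C)c(OC)c1 | intermediate
18 | bis(trifluoroacetyl) diketone, each COCH3 of 16 now COCH2COCF3 (used crude, not isolated) | COc1cc(O[Si](C(C)C)(C(C)C)C(C)C)c(C(=O)CC(=O)C(F)(F)F)c(c1)OCc1ccc(OC)c(OC)c1-c1c(OC)cc(O[Si](C(C)C)(C(C)C)C(C)C)c(C(=O)CC(=O)C(F)(F)F)c1OCc1cc(OC)c(O[Si](C(C)C)(C(C)C)C(C)C)c(OC)c1 | intermediate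
19 | bis(diazomethyl ketone) (racemic axis), precursor of the key step | COc1cc(O[Si](C(C)C)(C(C)C)C(C)C)c(C(=O)C=[N+]=[N-])c(c1)OCc1ccc(OC)c(OC)c1-c1c(OC)cc(O[Si](C(C)C)(C(C)C)C(C)C)c(C(=O)C=[N+]=[N-])c1OCc1cc(OC)c(O[Si](C(C)C)(C(C)C)C(C)C)c(OC)c1 | intermediate
20 | half-closed compound, ring F closed (2''S), ring A diazoketone still open (not isolated; the isomer with ring C closed first would react on in the same way) | COc1cc(O[Si](C(C)C)(C(C)C)C(C)C)c(C(=O)C=[N+]=[N-])c(c1)OCc1ccc(OC)c(OC)c1-c1c(OC)cc(O[Si](C(C)C)(C(C)C)C(C)C)c2c1O[C@H](c1cc(OC)c(O[Si](C(C)C)(C(C)C)C(C)C)c(OC)c1)CC2=O | intermediate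
21 | (2S,2''S)-5,5'',4'''-tris-O-(triisopropylsilyl) ether of the target, product of the key step | COc1cc(O[Si](C(C)C)(C(C)C)C(C)C)c2c(c1)O[C@H](c1ccc(OC)c(OC)c1-c1c(OC)cc(O[Si](C(C)C)(C(C)C)C(C)C)c3c1O[C@H](c1cc(OC)c(O[Si](C(C)C)(C(C)C)C(C)C)c(OC)c1)CC3=O)CC2=O | intermediate
22 | (2S,2''S)-5,5'',4'''-trihydroxy-7,3',4',7'',3''',5'''-hexamethoxy-2',8''-biflavanone | COc1cc(O)c2c(c1)O[C@H](c1ccc(OC)c(OC)c1-c1c(OC)cc(O)c3c1O[C@H](c1cc(OC)c(O)c(OC)c1)CC3=O)CC2=O | target

**Step count**
- Total step count: 14.
- Longest linear sequence: 9 steps (8 to 22 through steps 6–14).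

**Steps most likely to fail**

**1. Step 13.**
- Risk: attack of the aryl ether oxygen on the carbene, with ylide formation and 1,2-benzyl migration, may outrun insertion. The catalyst may also distinguish the diastereotopic hydrogens poorly in the atropisomer whose axis is mismatched with it.
- Fallback: the same C2–C3 and C2''–C3'' bonds are made by hydride abstraction instead of a carbene, setting out from 16. KHMDS then Ac2O (THF, −78 °C) should give the bis(enol acetate) F1. DDQ with 2,6-dichloropyridine and LiClO4 in 1,2-dichloroethane should take a hydride from each para-oxygenated benzylic ether CH2. Each cation should then be captured by the neighbouring enol acetate; this oxidative C–H cleavage with 6-endo cyclisation is known for benzylic ethers that carry enol acetates. The product is the stereorandom tris(silyl) biflavanone F2. Preparative chromatography on a chiral stationary phase should deliver the 2S,2''S isomer, and the route is rejoined at 21.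

**2. Step 10.**
- Risk: transmetalation may be slow in a coupling that creates four ortho substituents, which leaves time for protodeiodination. Hot aqueous phosphate may also strip the ring D silyl ether.
- Fallback: a base-free Negishi coupling, setting out from 11 and 7. Dihydropyran and PPTS (CH2Cl2, rt) should give the tetrahydropyranyl ether F3. n-BuLi (THF, −78 °C) should give the aryllithium F4, and ZnCl2 the arylzinc chloride F5. Coupling with 7 (Pd2(dba)3, RuPhos, THF, 60 °C) should give the protected biaryl F6. PPTS in EtOH (45 °C) removes the acetal, and the route is rejoined at 15.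

**3. Step 12.**
- Risk: the ortho silyl group may migrate from the aryl oxygen to the lithium enolate oxygen. One of the two crowded enolates may also be acylated incompletely, so that diazo transfer stops halfway.
- Fallback: a sequence without strong base, setting out from 16. TMSOTf and Et3N (CH2Cl2, 0 °C) should give the bis(trimethylsilyl enol ether) F7. NBS (THF, −78 °C) should give the bis(bromomethyl ketone) F8. N,N'-ditosylhydrazine and DBU (THF, 0 °C) should turn each CH2Br into CH=N2 by N-alkylation and loss of two sulfinates, and the route is rejoined at 19.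

**Further compounds**
F1 | step 13 | bis(enol acetate) of 16 | COc1cc(O[Si](C(C)C)(C(C)C)C(C)C)c(C(=C)OC(C)=O)c(c1)OCc1ccc(OC)c(OC)c1-c1c(OC)cc(O[Si](C(C)C)(C(C)C)C(C)C)c(C(=C)OC(C)=O)c1OCc1cc(OC)c(O[Si](C(C)C)(C(C)C)C(C)C)c(OC)c1
F2 | step 13 | tris(triisopropylsilyl) biflavanone as a mixture of all stereoisomers | COc1cc(O[Si](C(C)C)(C(C)C)C(C)C)c2c(c1)OC(c1ccc(OC)c(OC)c1-c1c(OC)cc(O[Si](C(C)C)(C(C)C)C(C)C)c3c1OC(c1cc(OC)c(O[Si](C(C)C)(C(C)C)C(C)C)c(OC)c1)CC3=O)CC2=O
F3 | step 10 | 2-[(2-bromo-3,4-dimethoxybenzyl)oxy]tetrahydro-2H-pyran (racemic) | COc1ccc(COC2CCCCO2)c(Br)c1OC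
F4 | step 10 | aryllithium from F3 | COc1ccc(COC2CCCCO2)c([Li])c1OC
F5 | step 10 | arylzinc chloride from F4 | COc1ccc(COC2CCCCO2)c([Zn]Cl)c1OC
F6 | step 10 | tetrahydropyranyl ether of 15 | CC(=O)c1c(OCc2cc(OC)c(O[Si](C(C)C)(C(C)C)C(C)C)c(OC)c2)c(-c2c(COC3CCCCO3)ccc(OC)c2OC)c(OC)cc1O[Si](C(C)C)(C(C)C)C(C)C
F7 | step 12 | bis(trimethylsilyl enol ether) of 16 | COc1cc(O[Si](C(C)C)(C(C)C)C(C)C)c(C(=C)O[Si](C)(C)C)c(c1)OCc1ccc(OC)c(OC)c1-c1c(OC)cc(O[Si](C(C)C)(C(C)C)C(C)C)c(C(=C)O[Si](C)(C)C)c1OCc1cc(OC)c(O[Si](C(C)C)(C(C)C)C(C)C)c(OC)c1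
F8 | step 12 | bis(bromomethyl ketone) | COc1cc(O[Si](C(C)C)(C(C)C)C(C)C)c(C(=O)CBr)c(c1)OCc1ccc(OC)c(OC)c1-c1c(OC)cc(O[Si](C(C)C)(C(C)C)C(C)C)c(C(=O)CBr)c1OCc1cc(OC)c(O[Si](C(C)C)(C(C)C)C(C)C)c(OC)c1
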